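**Retrosynthetic overview**
- The strategy rests on one feature. The vinyl group on C10 and the isopropenyl group on the adjacent ring carbon C5 form the 1,5-diene C1=C2–C10–C5–C4=C3. Bonding C2 to C4 and C1 to C3 folds this diene into a 1-methylbicyclo[2.2.0]hexane fused to the cyclohexane at C10–C5.
- Late disconnections, in order: O9 angelate (esterification); lactone ring C6–O–C12–C11–C7 (oxidation of a 2-methylene-1,4-diol); C6 ketone used to invert C5; thermal cycloreversion of the cage; C7–C11 bond (vinylcerium addition to a C7 ketone made by 1,2-carbonyl transposition).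
- Key disconnection: the central cyclobutane C10–C5–C4–C2 goes back to a 3-methylcyclohexenone (ring atoms, O8 and O9 from (−)-quinic acid) and 1-methylcyclobutene by [2+2] photocycloaddition.
- The cage stays closed as a mask for both alkenes while C6/C7 are hydroborated and oxidised. C5 is inverted only once C7 is quaternary, so the β-silyloxy group at C8 cannot be eliminated.
- Ring order: cyclohexane (chiral pool), then the central cyclobutane built onto the cyclobutene ring (step 10), then both four-membered rings opened (step 16), then the lactone (step 22).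

Key step: step 10

Numbering and faces:
- From the enone onward, ring atoms are C5–C10. C2 is the vinyl CH on C10 and C1 its CH2. C4 is the isopropenyl carbon on C5 and C3 its CH2. C11(=C13)–C12 is the lactone side chain on C7.
- β is the ring face that carries the C10 methyl group. α is the face that carries the C10–C2 bond.
- Quinic acid C1/C2/C3/C4/C5/C6 become C6/C5/C10/C9/C8/C7.
- The target SMILES reads as 5S,6S,7S,8S,9R,10S. This means 5β-isopropenyl, 6β-O (lactone cis-fused), 7α-OH, 8α-OH, 9β-O-angelate, 10β-methyl.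

Design remark: O9 carries TBS and O8 carries the more acid-stable TBDPS, so O9 can be freed alone for the esterification.

**Step 1**
Reactants: 1 (−)-quinic acid
Product: 2 3,4-O-isopropylidene-1,5-quinide (1,5-lactone 3,4-acetonide of quinic acid; all stereocentres as in 1)
Conditions: Me2C(OMe)2, p-TsOH·H2O (cat.), acetone, reflux
Reagents that add atoms: 2,2-dimethoxypropane, COC(C)(C)OC
Why: Acid-catalysed transketalisation selects the only cis-diol (O3/O4) while the carboxyl group lactonises onto the syn-axial O5, so the three secondary hydroxyls are told apart in one operation and no stereocentre is touched.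

**Step 2**
Reactants: 2 3,4-O-isopropylidene-1,5-quinide
Product: 3 1-(hydroxymethyl)-3,4-O-isopropylidenecyclohexane-1,3,4,5-tetraol (quinic numbering; configuration unchanged)
Conditions: NaBH4, EtOH, 0 °C → rt
Reagents that add atoms: none
Why: Borohydride reduction of an activated α-hydroxy lactone gives the primary alcohol, which frees O5 and creates a terminal 1,2-diol at C1.

**Step 3**
Reactants: 3 the triol acetonide
Product: 4 (3R,4S,5R)-5-hydroxy-3,4-(isopropylidenedioxy)cyclohexan-1-one
Conditions: NaIO4, H2O, 0 °C → rt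
Reagents that add atoms: none
Why: Malaprade glycol cleavage acts on the only free vicinal diol (C1–OH/CH2OH), removes the former carboxyl carbon as formaldehyde and leaves the C1 ketone.

**Step 4**
Reactants: 4 the β-hydroxy ketone
Product: 5 5-O-tert-butyldiphenylsilyl ether of 4 (3,4-cis-acetonide; 5-OTBDPS trans to O4)
Conditions: TBDPSCl, imidazole, DMF, rt
Reagents that add atoms: TBDPSCl, CC(C)(C)[Si](Cl)(c1ccccc1)c1ccccc1
Why: Standard silylation of an equatorial secondary alcohol under weakly basic conditions that do not start β-elimination, with TBDPS chosen because this oxygen (future O8) stays masked until the last step.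

**Step 5**
Reactants: 5 the silylated ketone
Product: 6 (4R,5R)-5-(tert-butyldiphenylsilyloxy)-4-hydroxycyclohex-2-en-1-one
Conditions: DBU (0.3 equiv), CH2Cl2, 0 °C
Reagents that add atoms: none
Why: E1cB elimination in which only the axial acetonide oxygen O3 is aligned with the enolate π system, so it leaves, the hemiketal anion sheds acetone and the γ-hydroxy enone with free O4 (future O9) forms while the equatorial OTBDPS group stays.

**Step 6**
Reactants: 6 the γ-hydroxy enone
Product: 7 (4R,5R)-4-(tert-butyldimethylsilyloxy)-5-(tert-butyldiphenylsilyloxy)cyclohex-2-en-1-one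
Conditions: TBSOTf, 2,6-lutidine, CH2Cl2, −78 → 0 °C
Reagents that add atoms: TBSOTf, CC(C)(C)[Si](C)(C)OS(=O)(=O)C(F)(F)F
Why: Silyl triflate silylation of a hindered allylic alcohol gives O9 a group that can later be cleaved in the presence of the TBDPS ether on O8.

**Step 7**
Reactants: 7 the bis-silylated enone
Product: 8 trimethylsilyl enol ether of the 3,4-trans 3-methyl-4-(TBSO)-5-(TBDPSO)cyclohexanone (C1=C2 enol ether)
Conditions: MeLi, CuI, Et2O, 0 °C; then 7, TMSCl, THF, −78 °C; Et3N
Reagents that add atoms: Me2CuLi, [Li+].C[Cu-]C; TMSCl, C[Si](C)(C)Cl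
Why: TMSCl-accelerated Gilman cuprate 1,4-addition traps the enolate as its silyl enol ether and so prevents β-elimination of the OTBDPS group; the methyl group should enter anti to the C4 OTBS group, but this centre is erased in step 8.

**Step 8**
Reactants: 8 the silyl enol ether
Product: 9 (4R,5R)-4-(tert-butyldimethylsilyloxy)-5-(tert-butyldiphenylsilyloxy)-3-methylcyclohex-2-en-1-one
Conditions: Pd(OAc)2 (1.1 equiv), MeCN, rt
Reagents that add atoms: none
Why: Saegusa–Ito oxidation, in which divalent palladium forms the C2-palladated ketone and β-hydride elimination of the C3–H restores the enone, now carrying the future C10 methyl group.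

**Step 9**
Reactants: 10 methylenecyclobutane
Product: 11 1-methylcyclobutene
Conditions: KOt-Bu (cat.), DMSO, rt; fractional distillation
Reagents that add atoms: none
Why: Base-catalysed prototropic isomerisation through the allyl anion moves the double bond into the more substituted endocyclic position, which is the favoured isomer.

**Step 10**
Reactants: 9 the 3-methyl enone; 11 1-methylcyclobutene
Product: 12 cis-anti-cis 10-(tert-butyldimethylsilyloxy)-9-(tert-butyldiphenylsilyloxy)-1,5-dimethyltricyclo[4.4.0.0(2,5)]decan-7-one (C6 ketone; 8α-OTBDPS; 9β-OTBS; C10–C2 and C5–C4 bonds α)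
Conditions: hν (medium-pressure Hg lamp, uranium-glass filter, λ > 330 nm), 11 (15 equiv), CH2Cl2, −70 °C, Ar
Reagents that add atoms: none
Why: Excitation of 9 and intersystem crossing give the twisted enone triplet, which bonds to 11 to form a triplet 1,4-diradical, and spin inversion with radical recombination makes the second bond, so C10–C2 and C5–C4 arise in one operation. The closest known reaction type is the intermolecular enone–cycloalkene [2+2] photocycloaddition, which is established for 3-alkylcyclohexenones with cyclobutenes as a photochemical entry to elemane ketones. The one ring closed is the central cyclobutane C10–C5–C4–C2, closed by 1,4-diradical collapse, and it should be cis-fused to the six-membered ring because the cis-bicyclo[4.2.0]octanone is the less strained outcome, which fixes C5 relative to C10. C10 is controlled by the substrate: allylic strain with the ring methyl group and the mutual repulsion of two bulky vicinal silyl ethers hold the C9 OTBS group pseudoaxial on the β face, so the alkene should bond from the α face along the axial trajectory. C2 and C4 are cis because they come from a four-membered cis-alkene, and the C1–C3 bridge should turn away from the cyclohexanone (anti) for steric reasons. The step needs regioselectivity (methyl-bearing C4 to C5, CH carbon C2 to C10), which rests only on avoiding two adjacent quaternary carbons, and facial selectivity, for which the allylic C9 silyl ether must outweigh the more remote α-oriented C8 OTBDPS group.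

**Step 11**
Reactants: 12 the photoadduct
Product: 13 triethylsilyl enol ether of 12 (C6(OTES)=C7; tricyclodec-7-ene)
Conditions: TESOTf, Et3N, CH2Cl2, 0 °C
Reagents that add atoms: TESOTf, CC[Si](CC)(CC)OS(=O)(=O)C(F)(F)F
Why: Soft enolisation with a silyl triflate and amine forms no free enolate, so the β-OTBDPS group is not expelled, and it goes toward C7 because a C5=C6 double bond would be tetrasubstituted and exocyclic to the strained cage.

**Step 12**
Reactants: 13 the TES enol ether
Product: 15 10-(TBSO)-9-(TBDPSO)-7-(triethylsilyloxy)-1,5-dimethyltricyclo[4.4.0.0(2,5)]decan-8-ol (6α-OTES; 7β-OH), via organoborane 14 (not isolated)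
Conditions: BH3·THF, THF, 0 °C → rt; then 3 M NaOH, 30% H2O2, 0 °C
Reagents that add atoms: H2O2, OO; BH3·THF, [BH3-][O+]1CCCC1 (boron in 14 only)
Why: Hydroboration–oxidation of a silyl enol ether places boron on the carbon remote from oxygen (C7) and gives the trans-2-silyloxy alcohol; syn addition should occur on the β face because the C4 methyl group of the cage covers the α face, and no other alkene is present since the diene is still masked.

**Step 13**
Reactants: 15 the alcohol
Product: 16 10-(TBSO)-9-(TBDPSO)-7-(triethylsilyloxy)-1,5-dimethyltricyclo[4.4.0.0(2,5)]decan-8-one (C7 ketone; 6α-OTES)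
Conditions: Dess–Martin periodinane, NaHCO3, CH2Cl2, rt
Reagents that add atoms: none
Why: Buffered Dess–Martin oxidation of an isolated secondary alcohol completes the 1,2-carbonyl transposition under non-basic conditions that leave the α-silyloxy centres C6 and C8 unepimerised.

**Step 14**
Reactants: 17 2-bromoprop-2-en-1-ol
Product: 18 (2-bromoallyloxy)(tert-butyl)dimethylsilane
Conditions: TBSCl, imidazole, CH2Cl2, rt
Reagents that add atoms: TBSCl, CC(C)(C)[Si](C)(C)Cl
Why: Routine silylation of a primary allylic alcohol.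

**Step 15**
Reactants: 16 the C7 ketone; 18 the bromide
Product: 21 8-[3-(tert-butyldimethylsilyloxy)prop-1-en-2-yl]-10-(TBSO)-9-(TBDPSO)-7-(triethylsilyloxy)-1,5-dimethyltricyclo[4.4.0.0(2,5)]decan-8-ol (7α-OH; C11 β), via vinyllithium 19 (not isolated), via organocerium reagent 20 (not isolated)
Conditions: 18 (3 equiv), t-BuLi (6 equiv), Et2O, −78 °C; CeCl3, THF, −78 °C; then 16, −78 °C; aq. NH4Cl at −78 °C
Reagents that add atoms: t-BuLi, [Li]C(C)(C)C (Li in 19 only); CeCl3, Cl[Ce](Cl)Cl (Ce and Cl in 20 only)
Why: Bromine–lithium exchange and organocerium 1,2-addition give a nucleophile of low basicity, so there is no enolisation toward C8 and no loss of the O9 silyloxide; the C4 methyl group of the cage and both flanking α-silyloxy groups close the α face, so the nucleophile should enter equatorially from the β face and set C7 with C11 β and OH α.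

**Step 16**
Reactants: 21 the tricyclic tertiary alcohol
Product: 22 5-epi-elematriene: 5α-isopropenyl; 6α-OTES; 7α-OH; 8α-OTBDPS; 9β-OTBS; 10α-vinyl; 12-OTBS; elema-1,3,11(13)-triene
Conditions: mesitylene (degassed), BHT (cat.), base-washed sealed tube, 200 °C
Reagents that add atoms: none
Why: Thermal cycloreversion of a bicyclo[2.2.0]hexane: homolysis of the strained central C2–C4 bond gives a cyclohexane-1,4-diyl that fragments at C1–C3 (or at C10–C5, then recloses by Cope rearrangement of the ten-membered 1,5-diene), so strain release from two fused cyclobutanes drives formation of the vinyl and isopropenyl groups, C10 should keep its configuration, and C5 emerges with the isopropenyl group still α, to be corrected in step 19.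

**Step 17**
Reactants: 22 the TES ether
Product: 23 the 6α,7α-diol (TES removed; other groups as in 22)
Conditions: PPTS (cat.), MeOH/CH2Cl2, 0 °C
Reagents that add atoms: none
Why: Graded acid methanolysis of silyl ethers, in which the TES ether is far more labile than the TBS and TBDPS ethers and the conditions are mild enough for the tertiary allylic alcohol.

**Step 18**
Reactants: 23 the diol
Product: 24 the C6 ketone, 5-epi series (5α-isopropenyl; 7α-OH; 8α-OTBDPS; 9β-OTBS; 12-OTBS)
Conditions: IBX, DMSO, rt
Reagents that add atoms: none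
Why: IBX oxidises the secondary hydroxyl of a secondary–tertiary 1,2-diol to the α-ketol without glycol cleavage and leaves alkenes and TBS/TBDPS ethers alone.

**Step 19**
Reactants: 24 the 5-epi ketone
Product: 26 the C6 ketone with natural C5 (5β-isopropenyl, trans to vinyl), via dilithium dienolate 25 (not isolated)
Conditions: LiHMDS (3 equiv), THF, −78 → 0 °C; then AcOH, THF, −78 °C
Reagents that add atoms: LiHMDS, [Li]N([Si](C)(C)C)[Si](C)(C)C (Li in 25 only)
Why: Deprotonation followed by kinetic reprotonation: with C7 quaternary the only acidic C–H next to the ketone is the doubly activated C5–H, so one cross-conjugated dienolate forms with no chance of E1cB loss of the C8 silyloxy group, and such dienolates protonate at the α-carbon along the axial direction (α face), which places the isopropenyl group equatorial (β) as in the more stable epimer.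

**Step 20**
Reactants: 26 the ketone
Product: 27 the 6β,7α-diol (5β-isopropenyl; 8α-OTBDPS; 9β-OTBS; 12-OTBS)
Conditions: Me4NBH(OAc)3, MeCN/AcOH, −30 → 0 °C
Reagents that add atoms: none
Why: Saksena–Evans hydroxyl-directed reduction, in which the axial 7α-OH binds the acetoxyborohydride and delivers hydride to the α face of C6, the face also left open by the axial C10 methyl group, so the axial 6β-alcohol should result.

**Step 21**
Reactants: 27 the diol
Product: 28 the 6β,7α,9β,12-tetraol 8-O-TBDPS ether
Conditions: HF·pyridine, pyridine, THF, 0 °C → rt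
Reagents that add atoms: none
Why: Graded fluoride desilylation, in which buffered HF·pyridine cleaves the primary allylic and the C9 TBS ethers much faster than the acid-stable TBDPS ether on O8.

**Step 22**
Reactants: 28 the tetraol
Product: 31 8α-(tert-butyldiphenylsilyloxy)-7α,9β-dihydroxyelema-1,3,11(13)-trien-12,6β-olide, via hydroxy enal 29 (not isolated), via lactol 30 (not isolated)
Conditions: MnO2 (activated, excess), CH2Cl2, rt
Reagents that add atoms: none
Why: MnO2 oxidation of a 2-methylene-1,4-diol: only the primary alcohol is allylic, its aldehyde is captured by the neighbouring 6β-OH as a five-membered lactol, and this is oxidised on to the cis-fused α-methylene-γ-lactone while the non-allylic C9 and tertiary C7 hydroxyls are untouched.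

**Step 23**
Reactants: 31 the hydroxy lactone; 32 angelic acid
Product: 34 the 9β-angelate 8-O-TBDPS ether, via mixed anhydride 33 (not isolated)
Conditions: 32, 2,4,6-trichlorobenzoyl chloride, Et3N, toluene, rt; then 31, 80 °C
Reagents that add atoms: 2,4,6-trichlorobenzoyl chloride, O=C(Cl)c1c(Cl)cc(Cl)cc1Cl (aroyl group in 33 only)
Why: Yamaguchi-type mixed-anhydride esterification without a nucleophilic catalyst is the standard way to form angelates without Z to E isomerisation, and only the secondary C9–OH can react because C7–OH is tertiary and O8 is silylated.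

**Step 24**
Reactants: 34 the silylated angelate
Product: 35 target, (5S,6S,7S,8S,9R,10S)-9-angeloyloxy-7,8-dihydroxyelema-1,3,11(13)-trien-12,6-olide
Conditions: HF·pyridine, THF, 0 °C → rt (polypropylene vessel)
Reagents that add atoms: none
Why: Fluoride cleavage of the last silyl ether under mildly acidic conditions forms no alkoxide, so neither acyl migration from O9 to O8 nor translactonisation onto O8 is triggered.

**Compound list**
1 | (−)-quinic acid | C1[C@H]([C@H]([C@@H](C[C@@]1(C(=O)O)O)O)O)O | starting material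
2 | 3,4-O-isopropylidene-1,5-quinide | C1[C@@H]2[C@H]([C@H]3C[C@]1(O)C(=O)O3)OC(C)(C)O2 | intermediate
3 | 1-(hydroxymethyl)-3,4-O-isopropylidenecyclohexane-1,3,4,5-tetraol | C1[C@@H]2[C@H]([C@H](O)C[C@]1(O)CO)OC(C)(C)O2 | intermediate
4 | (3R,4S,5R)-5-hydroxy-3,4-(isopropylidenedioxy)cyclohexan-1-one | C1[C@@H]2[C@H]([C@H](O)CC1=O)OC(C)(C)O2 | intermediate
5 | 5-O-TBDPS ether of 4 | C1[C@@H]2[C@H]([C@H](O[Si](c3ccccc3)(c3ccccc3)C(C)(C)C)CC1=O)OC(C)(C)O2 | intermediate
6 | (4R,5R)-5-(TBDPSO)-4-hydroxycyclohex-2-en-1-one | C1=CC(=O)C[C@@H](O[Si](c2ccccc2)(c2ccccc2)C(C)(C)C)[C@@H]1O | intermediate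
7 | (4R,5R)-4-(TBSO)-5-(TBDPSO)cyclohex-2-en-1-one | C1=CC(=O)C[C@@H](O[Si](c2ccccc2)(c2ccccc2)C(C)(C)C)[C@@H]1O[Si](C)(C)C(C)(C)C | intermediate
8 | TMS enol ether of the 3,4-trans 3-methyl ketone | C[C@H]1C=C(O[Si](C)(C)C)C[C@@H](O[Si](c2ccccc2)(c2ccccc2)C(C)(C)C)[C@@H]1O[Si](C)(C)C(C)(C)C | intermediate
9 | (4R,5R)-4-(TBSO)-5-(TBDPSO)-3-methylcyclohex-2-en-1-one | CC1=CC(=O)C[C@@H](O[Si](c2ccccc2)(c2ccccc2)C(C)(C)C)[C@@H]1O[Si](C)(C)C(C)(C)C | intermediate
10 | methylenecyclobutane | C=C1CCC1 | starting material
11 | 1-methylcyclobutene | CC1=CCC1 | intermediate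
12 | cis-anti-cis photoadduct (tricyclodecan-7-one) | C[C@]12[C@@H]3CC[C@]3(C)[C@H]1C(=O)C[C@@H](O[Si](c3ccccc3)(c3ccccc3)C(C)(C)C)[C@@H]2O[Si](C)(C)C(C)(C)C | intermediate
13 | TES enol ether of 12 | C[C@]12[C@@H]3CC[C@]3(C)[C@H]1C(O[Si](CC)(CC)CC)=C[C@@H](O[Si](c3ccccc3)(c3ccccc3)C(C)(C)C)[C@@H]2O[Si](C)(C)C(C)(C)C | intermediate
14 | C7 β-organoborane | C[C@]12[C@@H]3CC[C@]3(C)[C@H]1[C@@H](O[Si](CC)(CC)CC)[C@H](B)[C@@H](O[Si](c3ccccc3)(c3ccccc3)C(C)(C)C)[C@@H]2O[Si](C)(C)C(C)(C)C | intermediate (not isolated)
15 | 6α-OTES 7β-alcohol (tricyclodecan-8-ol) | C[C@]12[C@@H]3CC[C@]3(C)[C@H]1[C@@H](O[Si](CC)(CC)CC)[C@H](O)[C@@H](O[Si](c3ccccc3)(c3ccccc3)C(C)(C)C)[C@@H]2O[Si](C)(C)C(C)(C)C | intermediate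
16 | C7 ketone (tricyclodecan-8-one) | C[C@]12[C@@H]3CC[C@]3(C)[C@H]1[C@@H](O[Si](CC)(CC)CC)C(=O)[C@@H](O[Si](c3ccccc3)(c3ccccc3)C(C)(C)C)[C@@H]2O[Si](C)(C)C(C)(C)C | intermediate
17 | 2-bromoprop-2-en-1-ol | C=C(Br)CO | starting material
18 | (2-bromoallyloxy)(tert-butyl)dimethylsilane | C=C(Br)CO[Si](C)(C)C(C)(C)C | intermediate
19 | 2-lithioallyl TBS ether | [Li]C(=C)CO[Si](C)(C)C(C)(C)C | intermediate (not isolated)
20 | dichlorocerium derivative of 19 | Cl[Ce](Cl)C(=C)CO[Si](C)(C)C(C)(C)C | intermediate (not isolated)
21 | tricyclic tertiary alcohol (7α-OH, C11 β) | C[C@]12[C@@H]3CC[C@]3(C)[C@H]1[C@@H](O[Si](CC)(CC)CC)[C@](O)(C(=C)CO[Si](C)(C)C(C)(C)C)[C@@H](O[Si](c3ccccc3)(c3ccccc3)C(C)(C)C)[C@@H]2O[Si](C)(C)C(C)(C)C | intermediate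
22 | 5-epi-elematriene, 6α-OTES | C=C[C@@]1(C)[C@@H](C(=C)C)[C@@H](O[Si](CC)(CC)CC)[C@](O)(C(=C)CO[Si](C)(C)C(C)(C)C)[C@@H](O[Si](c2ccccc2)(c2ccccc2)C(C)(C)C)[C@@H]1O[Si](C)(C)C(C)(C)C | intermediate
23 | 5-epi 6α,7α-diol | C=C[C@@]1(C)[C@@H](C(=C)C)[C@@H](O)[C@](O)(C(=C)CO[Si](C)(C)C(C)(C)C)[C@@H](O[Si](c2ccccc2)(c2ccccc2)C(C)(C)C)[C@@H]1O[Si](C)(C)C(C)(C)C | intermediate
24 | 5-epi C6 ketone | C=C[C@@]1(C)[C@@H](C(=C)C)C(=O)[C@](O)(C(=C)CO[Si](C)(C)C(C)(C)C)[C@@H](O[Si](c2ccccc2)(c2ccccc2)C(C)(C)C)[C@@H]1O[Si](C)(C)C(C)(C)C | intermediate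
25 | dilithium alkoxide dienolate | [Li+].[Li+].C=C[C@@]1(C)C(C(C)=C)=C([O-])[C@]([O-])(C(=C)CO[Si](C)(C)C(C)(C)C)[C@@H](O[Si](c2ccccc2)(c2ccccc2)C(C)(C)C)[C@@H]1O[Si](C)(C)C(C)(C)C | intermediate (not isolated)
26 | C6 ketone, 5β-isopropenyl | C=C[C@@]1(C)[C@H](C(=C)C)C(=O)[C@](O)(C(=C)CO[Si](C)(C)C(C)(C)C)[C@@H](O[Si](c2ccccc2)(c2ccccc2)C(C)(C)C)[C@@H]1O[Si](C)(C)C(C)(C)C | intermediate
27 | 6β,7α-diol | C=C[C@@]1(C)[C@H](C(=C)C)[C@H](O)[C@](O)(C(=C)CO[Si](C)(C)C(C)(C)C)[C@@H](O[Si](c2ccccc2)(c2ccccc2)C(C)(C)C)[C@@H]1O[Si](C)(C)C(C)(C)C | intermediate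
28 | 6β,7α,9β,12-tetraol 8-O-TBDPS ether | C=C[C@@]1(C)[C@H](C(=C)C)[C@H](O)[C@](O)(C(=C)CO)[C@@H](O[Si](c2ccccc2)(c2ccccc2)C(C)(C)C)[C@@H]1O | intermediate
29 | hydroxy enal | C=C[C@@]1(C)[C@H](C(=C)C)[C@H](O)[C@](O)(C(=C)C=O)[C@@H](O[Si](c2ccccc2)(c2ccccc2)C(C)(C)C)[C@@H]1O | intermediate (not isolated)
30 | lactol (C12 epimers) | C=C[C@@]1(C)[C@H](C(=C)C)[C@@H]2OC(O)C(=C)[C@]2(O)[C@@H](O[Si](c3ccccc3)(c3ccccc3)C(C)(C)C)[C@@H]1O | intermediate (not isolated)
31 | 8-O-TBDPS 7,9-dihydroxy lactone | C=C[C@@]1(C)[C@H](C(=C)C)[C@@H]2OC(=O)C(=C)[C@]2(O)[C@@H](O[Si](c3ccccc3)(c3ccccc3)C(C)(C)C)[C@@H]1O | intermediate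
32 | angelic acid | C/C=C(/C)C(=O)O | starting material
33 | angelic 2,4,6-trichlorobenzoic anhydride | C/C=C(/C)C(=O)OC(=O)c1c(Cl)cc(Cl)cc1Cl | intermediate (not isolated)
34 | 9-angelate 8-O-TBDPS ether | C=C[C@@]1(C)[C@H](C(=C)C)[C@@H]2OC(=O)C(=C)[C@]2(O)[C@@H](O[Si](c3ccccc3)(c3ccccc3)C(C)(C)C)[C@@H]1OC(=O)/C(C)=C\C | intermediate
35 | CNP0114166.3 | C=C[C@@]1(C)[C@H](C(=C)C)[C@@H]2OC(=O)C(=C)[C@]2(O)[C@@H](O)[C@@H]1OC(=O)/C(C)=C\C | target

**Step count**
Total steps: 24. Longest linear sequence: 22 (steps 1–8, 10–13 and 15–24, from (−)-quinic acid).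

**Steps most likely to fail**

1. Step 10.
   - What may go wrong: the cyclobutene may bond the wrong way round (methyl-bearing carbon to C10), because regiocontrol is purely steric. It may also approach the β face, because the α face still feels the pseudoaxial O8 silyl ether.
   - Fallback: an acceptor group on the alkene serves as a regiodirecting handle. Setting out from 9, irradiation with purchasable methyl cyclobut-1-ene-1-carboxylate (COC(=O)C1=CCC1) should give the C4-methoxycarbonyl photoadduct F1, since the acceptor-bearing carbon of such alkenes bonds preferentially to the enone α-carbon C5. TESOTf/Et3N should convert it into the ester TES enol ether F2. DIBAL-H should reduce the ester to the neopentyl-type primary alcohol F3, and MsCl/Et3N should give the mesylate F4. Hydride displacement with LiBHEt3 in warm THF turns the CH2OMs group into the C4 methyl group. The product is 13, where the route is rejoined.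

2. Step 16.
   - What may go wrong: at 200 °C the free tertiary allylic alcohol may lose water or accept a silyl shift. If the ten-membered diene intervenes and ring-flips before the Cope closure, the configuration at C10 may erode.
   - Fallback: the cycloreversion is moved ahead of the C7–C11 bond formation, onto a substrate with no heat-sensitive carbinol. Setting out from 16, thermolysis under the same neutral conditions should give the ring-opened 5-epi C7 ketone F5. Addition of the organocerium reagent 20 to it should be steered to the β face by the axial 5α-isopropenyl group and the two α-silyloxy groups. This rejoins the route at 22.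

3. Step 19.
   - What may go wrong: removal of the hindered, initially equatorial C5 proton may be slow. That would leave time for an acyloin shift of the C7 alkoxide. Part of the dienolate may also be protonated at its terminal carbon.
   - Fallback: the ketone is first conjugated on purpose. Setting out from 24, warm DBU in toluene should move the double bond into conjugation to give the isopropylidene enone F6. Its unhindered γ-methyl protons are easily removed by LiHMDS or LDA. This deconjugative deprotonation leads to the same dienolate 25, and cold AcOH quench rejoins the route at 26.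

**Further compounds**
F1 | step 10 | C4-methoxycarbonyl photoadduct (cis-anti-cis keto ester) | C[C@]12[C@@H]3CC[C@]3(C(=O)OC)[C@H]1C(=O)C[C@@H](O[Si](c3ccccc3)(c3ccccc3)C(C)(C)C)[C@@H]2O[Si](C)(C)C(C)(C)C
F2 | step 10 | ester TES enol ether | C[C@]12[C@@H]3CC[C@]3(C(=O)OC)[C@H]1C(O[Si](CC)(CC)CC)=C[C@@H](O[Si](c3ccccc3)(c3ccccc3)C(C)(C)C)[C@@H]2O[Si](C)(C)C(C)(C)C
F3 | step 10 | C4-hydroxymethyl TES enol ether | C[C@]12[C@@H]3CC[C@]3(CO)[C@H]1C(O[Si](CC)(CC)CC)=C[C@@H](O[Si](c3ccccc3)(c3ccccc3)C(C)(C)C)[C@@H]2O[Si](C)(C)C(C)(C)C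
F4 | step 10 | C4-mesyloxymethyl TES enol ether | C[C@]12[C@@H]3CC[C@]3(COS(C)(=O)=O)[C@H]1C(O[Si](CC)(CC)CC)=C[C@@H](O[Si](c3ccccc3)(c3ccccc3)C(C)(C)C)[C@@H]2O[Si](C)(C)C(C)(C)C
F5 | step 16 | ring-opened 5-epi C7 ketone (6α-OTES) | C=C[C@@]1(C)[C@@H](C(=C)C)[C@@H](O[Si](CC)(CC)CC)C(=O)[C@@H](O[Si](c2ccccc2)(c2ccccc2)C(C)(C)C)[C@@H]1O[Si](C)(C)C(C)(C)C
F6 | step 19 | conjugated 5-isopropylidene C6 ketone | C=C[C@@]1(C)C(=C(C)C)C(=O)[C@](O)(C(=C)CO[Si](C)(C)C(C)(C)C)[C@@H](O[Si](c2ccccc2)(c2ccccc2)C(C)(C)C)[C@@H]1O[Si](C)(C)C(C)(C)C
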